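The earlier runs and the new flask stem from a simulated flask with constants of no real substance; scatter was added.

I count chains through Z.

common to all: X 2.1 M
- noon: Z 6.7 mM; run made earlier
- winter: Z 15 mM; run made earlier
- flask: Z 10 mM; time 8.0 min

- noon (time / min: J / %, X / %): 0.667: 0, 99.2; 2.00: 5.5, 95.5; 4.00: 7.4, 92.6; 6.00: 12.9, 86.8; 8.00: 15.8, 84.2
- winter (time / min: J / %, X / %): 0.667: 1.9, 100.3; 1.33: 3.1, 96.6; 2.50: 9.7, 92.2; 4.00: 13.9, 87.5; 8.00: 26.5, 73.7

(standard deviation of a reading: 1 percentage point)

- average number of monomer units in a chain (chains begun, living or dead) at 8.0 min
- part of the X that has reacted at 8.0 min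

- the average divides the monomer in chains by the number of chains begun, living and dead together
- what may be going on: Q -> D; X + Z -> Q + J; X + Q -> J + Q; J + Q -> X + Q; 2 Z -> E
- the earlier runs do not show the number of chains; that part of a forecast is a guess

The flask's Z lies between the Z of the noon and winter runs. At 8.0 min they have used 15.8% and 26.3% of their X, which brackets c from below and above. I tighten this with the order in Z of the first-order slope:

order = ln(winter slope / noon slope) / ln(winter Z / noon Z) = 0.712

c = 20.4%

Z is the limiting reagent for chains, charged in less than X. Its balance is:

Z charged = Z left + chains begun + two × E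

floor = c × X charged / Z charged = 42.9

I call this the chain floor: reacted X per Z charged, the dp if every Z begins a chain. In general, dp is the floor divided by the part of Z that began chains.

If the slope follows living ends and noon's part is at most one, the order below one caps the flask's part, which lifts the lower bound on dp above the floor:

dp above 48.2

From above, the readings give dp no bound, since none shows chains.

The forecast says c 20.5% (18% to 23%) and dp 80 (43 to 250), its central dp above my bound and the low end of its range below that bound, adding “This figure is a guess”.

The flask gives dp 72.2 and c 20.8%.

    Q → D (k = 0.0718 /min)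
    X + Z → Q + J (k = 0.277 /M/min)
    X + Q → J + Q, rate k3*[Q]*[X] (k = 7.89 /M/min)
    J + Q → X + Q, rate k4*[Q] as long as [J] is above zero (k = 1.22 /min)
    2 Z → E (k = 43.3 /M/min)

At the flask's charge, each Z goes towards E at 0.866 /min and into chains at 0.582 /min, so at the start E takes Z faster. With the flask's c, floor over dp then puts the part of Z that began chains at 0.604 in this flask. A neighbour flask with 0.53 M of X has the same start towards E but enters chains at 0.147 /min. Its floor of 3.80 against its dp of 14.0 gives a part of 0.272.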